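At early times the spring run climbed to 51.2 % of the charge within 2.00 h, so I asked what stops it, and I kept the books on partner, the reagent charged in the smaller amount.

all flasks: solid substrate 1.5 M
- spring: partner 1.2 M; protic impurity 0.50 M; run made earlier
- dusk: partner 1.2 M; protic impurity 1.1 M; run made earlier
- summer: partner 2.4 M; protic impurity 0.75 M; run made earlier
- flask: partner 1.20 M; protic impurity 0.750 M; time 40 h

| run | time / h | target / % |
|---|---|---|
| spring | 1.00 | 39.8 |
| spring | 2.00 | 51.2 |
| spring | 5.00 | 54.8 |
| spring | 10.0 | 51.7 |
| spring | 25.0 | 45.5 |
| dusk | 1.00 | 35.1 |
| dusk | 2.00 | 43.3 |
| dusk | 5.00 | 42.7 |
| dusk | 10.0 | 36.4 |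
| dusk | 25.0 | 26.2 |
| summer | 1.00 | 65.4 |
| summer | 2.00 | 77.3 |
| summer | 5.00 | 83.4 |
| summer | 10.0 | 85.5 |
| summer | 25.0 | 85.7 |

(scatter of a reading: 0.5 percentage points)

- in percentages every species weighs as the solid substrate in it: one side product or self-condensation product A or self-condensation product B counts as two
- for target the solid product is counted in
- as a solid, counted per litre of solution: solid substrate, solid product
- reactions considered so far: solid substrate <-> dissolved substrate; dissolved substrate + partner -> target; dissolved substrate + target -> side product; solid product <-> target; partner + protic impurity -> quenched reagent; 2 solid substrate -> self-condensation product A; 2 solid substrate -> self-condensation product B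
- at the start none of the solid substrate is in solution

- time up to 40 h at which target stands highest
- the amount of target, in percent of the solid substrate charged, at that time

1. Main step first. Partner was the smaller charge, the limiting reagent, at 0.800 of the solid substrate charge. One partner makes one target, so coupling by itself gives that fraction in spring, dusk and the flask.

2. Then the quench. Had the protic impurity taken its full charge of partner first, spring would have kept 0.467 and dusk 0.0667. But their highest readings were 54.8 % and 43.3 %. So the impurity took part of what it could, and I needed a measured price, not a subtraction.

3. Then the rest. Summer, with partner at 1.60 of the charge, ended at 85.7 %, so 14 percentage points went elsewhere. Spring sank to 45.5 % by 25.0 h, so target was also lost after its top.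

4. Spring and dusk share their substrate and partner charges, so I read their gap as the work of the impurity. The highest reading fell 11 points for 0.400 more impurity, which gives 0.287, the impurity price: top target lost per unit of impurity charged, both as fractions of the solid substrate charge.

5. The flask carried 0.167 more impurity than spring, so I reckoned a top of 0.500, somewhere between 2.00 h and 5.00 h, the times of the highest readings in dusk and spring.

6. The forecast said 51 % (range 48.5 % to 53 %) at 3.5 h (2.7 h to 4.8 h), a little above my top, holding that “quenching is not instantaneous and competes with coupling”.

7. The flask gave 50.1 % at 3.71 h, inside both ranges.

    solid substrate ⇌ dissolved substrate, rate k1*(cs1 - [dissolved substrate]) while solid is left; crystals form when [dissolved substrate] > cs1 (solubility = 0.930 M, k = 0.00270 /s)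
    dissolved substrate + partner → target (k = 3.20 × 10⁻⁴ /M/s)
    dissolved substrate + target → side product (k = 2.10 × 10⁻⁵ /M/s)
    solid product ⇌ target, rate k4*(cs4 - [target]) while solid is left; crystals form when [target] > cs4 (solubility = 0.560 M, k = 0.00910 /s)
    partner + protic impurity → quenched reagent (k = 1.50 × 10⁻⁴ /M/s)
    2 solid substrate → self-condensation product A (k = 1.10 × 10⁻⁴ /M/s)
    2 solid substrate → self-condensation product B (k = 1.70 × 10⁻⁷ /M/s)

The largest single effect on the best of the flask was the using up of partner: with that taken away, the best rose from 50.1 % to 85.5 %. The quench is a part of it: with the quench removed, the best of the flask rose to 69.7 %. Read back from the flask, the impurity price came to 0.282, against the 0.287 I carried. Applied to the neighbour flask with 0.300 of impurity, the price gave a top of 0.558, and the best of that neighbour flask stood at 56.3 %.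

The readings were computed on assumed constants.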